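## The problem

Compound 25 is a bisabolane-type cyclohexane. Ring carbons C1–C6 carry a methyl group (C1), a free hydroxyl (C2), a branched seven-carbon chain (C4) and an angelate (C5); the chain (C7–C11) has a methyl-bearing C7, an allylic acetate at C9 and a trisubstituted C10=C11 alkene. Ring and chain meet in one C4–C7 bond between two stereocentres, so the route must either couple two chiral fragments there or grow the chain from a ring that already carries a short stub at C4. Of the six stereocentres, the four on the ring (1S,2R,4S,5R in this numbering) can control one another through a chair: the C1 methyl, the C5 oxygen and the C4 substituent are equatorial and only the C2 oxygen is axial. C7 is next to C4 and can feel the ring, whereas C9 is insulated by C8 and needs reagent control. Three secondary oxygens must end as three different functions (hydroxyl at C2, angelate at C5, acetate at C9), so they must be distinguished by the order in which they are unveiled. The angelate isomerises to the tiglate under nucleophilic catalysis, base or long heating and cannot pass through organometallic steps; the C9 acetate is allylic to an electron-rich alkene and is prone to ionisation under acid or zerovalent palladium; the C10=C11 alkene must survive every reduction of other alkenes. The enabling feature is the C4–C5 bond: C5 is a carbinol carbon and C4 bears a carbon (C7) carrying one methyl and one methylene, which is the homoallylic alcohol/isopropenyl pattern left by a carbonyl-ene reaction, with C1, C4 and C5 substituents equatorial as in isopulegol.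

## Retrosynthesis

**Ring oxygens.** Target 25 is traced to its C2 silyl ether 24, and 24 to alcohol 21 and angelic acid 22 by cutting the C5 O–acyl bond. Placing the angelate late keeps it away from strong base and hydrogenation. The acetate is already present in 21, because C9 is acylated at a stage when it is the only free hydroxyl; cutting the acetate last would require telling C5 and C9 hydroxyls apart with both free. The forward steps must esterify without Z to E isomerisation and desilylate without harming two esters.

**C7–H.** Alcohol 21 comes from bis-silyl ether 20, and 20 from the 1,1-disubstituted alkene 19 by removing the hydrogens added across C7=CH2. Bringing C7 in on a separate chiral fragment would need a C4–C7 coupling between two stereocentres; leaving C7 as an sp2 carbon until the ring exists is simpler, but the hydrogenation must choose a face.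
- In the rotamer that keeps C4–H eclipsed with the C7=CH2 bond, the faces are flanked by the C5 oxygen and by the C3 methylene. Delivery from the C5 side gives 7S; delivery from the C3 side gives 7R.
- A free C5 hydroxyl would bind a cationic rhodium or iridium catalyst and send hydrogen to the wrong face. The hydrogenation is therefore run before the C5 silyl ether is removed, with a neutral non-coordinating catalyst, so that the triethylsilyloxy group screens that face.
- The catalyst must also leave the C10=C11 alkene and the allylic acetate alone.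

**C8–C9.** Acetate 19 is the ester of homoallylic alcohol 18, which is cut at C8–C9 into isopropenyl compound 13 and 3-methylbut-2-enal 14. This cut is preferred to C7–C8 or C9–C10 because the isopropenyl methyl of 13 already is C8. Deprotonation gives allylpotassium 15 and, after transfer to boron, allylborane 16, whose addition to 14 makes the bond and sets C9 under control of the boron ligands, independent of the distant ring. The precursor is five carbons and one stereocentre simpler. The forward step needs metalation at the methyl group only and silyl ethers that survive the base, which is why the C5 hydroxyl of 12 is capped as triethylsilyl ether 13.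

**C4–C5 (key).** Cyclohexanol 12 is opened at C4–C5 to acyclic aldehyde 11: C5 becomes the aldehyde carbon, C4 an alkene carbon and the isopropenyl group an isopropylidene terminus. Compared with aldol- or Michael-type closures at C1–C2 or C2–C3, this cut removes the ring and two stereocentres at once, adds no functional group foreign to the target, and leaves C1 and C2 to be made in an open chain. The forward reaction must pass through the chair with the C1 methyl equatorial and the C2 silyloxy group axial; this is where the plan depends on a conformational energy difference.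

**Chain.** Aldehyde 11 is the oxidation product of alcohol 10, made by anti-Markovnikov hydration of the vinyl group of silyl ether 8 through borane 9; 8 is the protected form of homoallylic alcohol 7. In 7 the methyl-bearing and oxygen-bearing carbons (C1 and C2 of the target) are anti in the zigzag chain, which is what a cis relationship on the ring requires. Cutting the bond between them gives 4-methylpent-3-enal 2 and a crotyl unit. The anti relationship calls for the E reagent, crotylborane 5, made from trans-but-2-ene 3 through crotylpotassium 4; the boron ligands fix the absolute sense. Aldehyde 2 comes from commercial alcohol 1 by oxidation. Both stereocentres are thus set in one reagent-controlled step from two achiral pieces; the price is that 2 is a β,γ-unsaturated aldehyde that must be used at once.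

## Roads not taken

Alternative 1: The two ring C–O bonds (C2–O and C5–O) are cut together, leading back to cyclohexa-1,3-diene A1, which already carries the complete acetoxylated side chain. Forward, singlet oxygen A2 (O2, light, tetraphenylporphyrin) would add across C2 and C5 from the face opposite the C4 substituent to give endoperoxide A3.
- Merits: one step installs both ring oxygens, cis to each other and trans to the side chain as in 25. The facial control by the C4 substituent is more secure than the axial/equatorial discrimination on which the chosen key step relies.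
- Weak points: the C10=C11 alkene of A1 is the kind of electron-rich trisubstituted alkene that undergoes the ene reaction with A2 at a rate comparable to the cycloaddition. A1 is a labile, easily aromatised diene whose C4, C7 and C9 centres would still have to be made. A3 then needs O–O reduction, hydrogenation of C6=C1 from the face opposite the two new hydroxyls (their directing effect favours the other face and would put the C1 methyl trans to the C2 hydroxyl), and mono-angeloylation of a diol with two secondary hydroxyls.
- Comparison: the chosen plan fixes C1 before the ring exists and differentiates the three oxygens as each appears. Against the better facial control of the cycloaddition it sets a key step with no competing reactive site.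

Alternative 2: The cut is in the chain: C7–CH3 and C8–C9 are disconnected, leading back to vinylcyclohexane A4 with both ring oxygens silylated. Forward, trimethylaluminium A5 would add across the vinyl group under catalysis by bis(1-neomenthylindenyl)zirconium dichloride, and the alkylalane would be acylated in the same flask with 3-methylbut-2-enoyl chloride A6 and Pd(PPh3)4 to give enone A7.
- Merits: C7 is set by the catalyst and not by the substrate. This is a real advantage over the chosen plan, where C7 depends on a substrate-controlled hydrogenation. Two C–C bonds form in one pot and A7 holds the whole skeleton.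
- Weak points: the alkene of A4 sits on a secondary ring carbon next to a silyloxy group, a substrate class on which the methylalumination is slow and less selective. C9 arrives as a ketone and needs a separate enantioselective reduction. The disconnection does nothing for the ring: A4 has all four ring stereocentres and needs its own synthesis.
- Comparison: the chosen plan keeps the three carbons that the ene reaction delivers and sets C9 together with the C8–C9 bond. What it concedes is reagent control at C7.

Alternative 3: The ring is cut at C2–C3 and C6–C1, leading to α-methylene ketone A8 (C3 to C6 plus the side chain) and hydroxyacetone A9 (C1, C2 and the C1 methyl). Forward, a chiral primary amine with an acid co-catalyst would add the hydroxylated carbon of A9 to the methylene group of A8, and aldol condensation of C6 onto C1 would close cyclohexenone A10.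
- Merits: the route is convergent, the chain centres C7 and C9 are made on a small acyclic piece, C2 is set catalytically, and the longest linear sequence could well be shorter than in the chosen plan.
- Weak points: C4 is α to the C5 ketone and is set only by equilibration against an acyclic neighbour (C7), which gives little bias. A10 still lacks the C1 and C5 centres: the ketone must be reduced to an equatorial alcohol and the alkene hydrogenated with the methyl ending cis to the C2 hydroxyl, again against that hydroxyl's directing effect. A8 is an unhindered α-methylene ketone prone to dimerisation.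
- Comparison: the chosen plan is longer and linear, but all four ring centres are fixed when the ring closes and none is left to a later substrate-controlled reduction.

Key step: step 6

Remark: atom numbers C1–C11 are those of the target (ring C1 CHMe, C2 CHOH, C3, C4, C5 acyloxy carbon, C6; chain C7 CHMe, C8, C9 CHOAc, C10, C11) and are used for all intermediates; compounds 1, 3, 14 and 22 and both antipodes of Ipc2BOMe (B-methoxydiisopinocampheylborane) are taken as purchased.

## Route

Step 1
Reactants: 1 4-methylpent-3-en-1-ol
Product: 2 4-methylpent-3-enal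
Conditions: Dess–Martin periodinane, NaHCO3, CH2Cl2, 0 °C; used at once without purification
Reagents that add atoms: none
Why: Dess–Martin oxidation of a primary alcohol stops at the aldehyde under non-aqueous conditions; bicarbonate buffering and immediate use are meant to keep the β,γ-alkene from moving into conjugation.

Step 2
Reactants: 2 4-methylpent-3-enal; 3 trans-but-2-ene
Product: 7 (3S,4R)-3,7-dimethylocta-1,6-dien-4-ol, via (E)-crotylpotassium 4 (not isolated), via (E)-crotyldiisopinocampheylborane 5 (not isolated), via diisopinocampheylborinate 6 (not isolated)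
Conditions: 3, n-BuLi, KOt-Bu, THF, −78 to −45 °C; (−)-Ipc2BOMe, −78 °C; BF3·OEt2; 2, −78 °C; NaOH, H2O2, 0 °C to rt
Reagents that add atoms: none
Why: Brown crotylboration: metalation of 3 at low temperature keeps the E geometry, and borane 5 adds through a chair Zimmerman–Traxler transition state, so the E reagent gives the anti methyl/hydroxyl pair. The isopinocampheyl groups of (−)-Ipc2BOMe (from (+)-α-pinene) select the aldehyde Si face, which sets 3S,4R; oxidative work-up cleaves borinate 6.

Step 3
Reactants: 7 (3S,4R)-3,7-dimethylocta-1,6-dien-4-ol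
Product: 8 tert-butyl{[(3S,4R)-3,7-dimethylocta-1,6-dien-4-yl]oxy}dimethylsilane
Conditions: TBSCl, imidazole, DMF, rt
Reagents that add atoms: tert-butyldimethylsilyl chloride, CC(C)(C)[Si](C)(C)Cl
Why: Standard silylation of a secondary alcohol; the silyl ether masks the future C2 hydroxyl to the end of the route and prevents lactol formation in 11.

Step 4
Reactants: 8 tert-butyl{[(3S,4R)-3,7-dimethylocta-1,6-dien-4-yl]oxy}dimethylsilane
Product: 10 (3S,4R)-4-(tert-butyldimethylsilyloxy)-3,7-dimethyloct-6-en-1-ol, via B-alkyl-9-borabicyclo[3.3.1]nonane 9 (not isolated)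
Conditions: 9-BBN, THF, 0 °C to rt; NaOH, H2O2, 0 °C
Reagents that add atoms: hydrogen peroxide, OO
Why: Hydroboration–oxidation: the bulky 9-BBN adds only to the monosubstituted alkene, anti-Markovnikov, and leaves the trisubstituted alkene; no stereocentre is touched.

Step 5
Reactants: 10 (3S,4R)-4-(tert-butyldimethylsilyloxy)-3,7-dimethyloct-6-en-1-ol
Product: 11 (3S,4R)-4-(tert-butyldimethylsilyloxy)-3,7-dimethyloct-6-enal
Conditions: Dess–Martin periodinane, NaHCO3, CH2Cl2, 0 °C to rt
Reagents that add atoms: none
Why: Dess–Martin oxidation to the aldehyde; the α-carbon is a methylene, so the methyl-bearing centre cannot epimerise.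

Step 6
Reactants: 11 (3S,4R)-4-(tert-butyldimethylsilyloxy)-3,7-dimethyloct-6-enal
Product: 12 (1R,2S,4R,5S)-4-(tert-butyldimethylsilyloxy)-5-methyl-2-(prop-1-en-2-yl)cyclohexan-1-ol
Conditions: ZnBr2, CH2Cl2, −20 to 0 °C
Reagents that add atoms: none
Why: ZnBr2 binds the aldehyde oxygen, and the trisubstituted alkene carbon (C4 of the target) attacks the activated carbonyl carbon (C5) while a hydrogen of an alkene methyl group passes to oxygen, a concerted but asynchronous intramolecular carbonyl-ene reaction. The closest known reaction is the ZnBr2-promoted cyclisation of citronellal to isopulegol. The cyclohexane closes in the 6-exo mode with respect to both the carbonyl group and the alkene, through a chair-like transition state. C5 and C4 are the new stereocentres: the zinc-bound oxygen and the forming isopropenyl group both sit equatorial, which gives the trans C4/C5 relationship, and their absolute sense follows from the existing C1 centre, whose methyl group sits equatorial. The selectivity needed is for this chair over its ring-flipped partner (methyl axial, silyloxy equatorial), which would give the C4,C5-bis-epimer. It rests on the larger tabulated conformational energy of methyl (about 1.7 kcal/mol) than of a silyloxy group (about 1 kcal/mol), helped by low temperature and a bulky, non-chelating silyl ether. The cis alcohol from an axial carbonyl oxygen should be disfavoured as in the parent reaction.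

Step 7
Reactants: 12 (1R,2S,4R,5S)-4-(tert-butyldimethylsilyloxy)-5-methyl-2-(prop-1-en-2-yl)cyclohexan-1-ol
Product: 13 (1R,2S,4R,5S)-4-(tert-butyldimethylsilyloxy)-5-methyl-2-(prop-1-en-2-yl)-1-(triethylsilyloxy)cyclohexane
Conditions: TESCl, imidazole, DMAP, DMF, 0 °C to rt
Reagents that add atoms: triethylsilyl chloride, CC[Si](CC)(CC)Cl
Why: Silylation of the C5 hydroxyl; the triethylsilyl ether survives the superbase, screens one face of the neighbouring alkene in step 10 and can later be removed without loss of the C2 silyl ether.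

Step 8
Reactants: 13 (1R,2S,4R,5S)-4-(tert-butyldimethylsilyloxy)-5-methyl-2-(prop-1-en-2-yl)-1-(triethylsilyloxy)cyclohexane; 14 3-methylbut-2-enal
Product: 18 (4R)-2-[(1S,2R,4R,5S)-4-(tert-butyldimethylsilyloxy)-5-methyl-2-(triethylsilyloxy)cyclohexyl]-6-methylhepta-1,5-dien-4-ol, via allylpotassium 15 (not isolated), via allyldiisopinocampheylborane 16 (not isolated), via diisopinocampheylborinate 17 (not isolated)
Conditions: 13, n-BuLi, KOt-Bu, THF, −78 to −45 °C; (+)-Ipc2BOMe, −78 °C; BF3·OEt2; 14, −78 °C; NaOH, H2O2, 0 °C
Reagents that add atoms: none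
Why: Allylic metalation of the isopropenyl methyl group with the n-BuLi/KOt-Bu superbase (as with 2-methylpropene and limonene), transfer to boron and Brown allylboration of enal 14 form C8–C9. The isopinocampheyl groups of (+)-Ipc2BOMe (from (−)-α-pinene) direct the chair transition state to the aldehyde Re face, which sets 9R by reagent control.

Step 9
Reactants: 18 (4R)-2-[(1S,2R,4R,5S)-4-(tert-butyldimethylsilyloxy)-5-methyl-2-(triethylsilyloxy)cyclohexyl]-6-methylhepta-1,5-dien-4-ol
Product: 19 (4R)-2-[(1S,2R,4R,5S)-4-(tert-butyldimethylsilyloxy)-5-methyl-2-(triethylsilyloxy)cyclohexyl]-6-methylhepta-1,5-dien-4-yl acetate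
Conditions: Ac2O, pyridine, DMAP, CH2Cl2, 0 °C to rt
Reagents that add atoms: acetic anhydride, CC(=O)OC(C)=O
Why: DMAP-catalysed acetylation of the only free hydroxyl; the C9–O bond is not broken, so the configuration is retained.

Step 10
Reactants: 19 (4R)-2-[(1S,2R,4R,5S)-4-(tert-butyldimethylsilyloxy)-5-methyl-2-(triethylsilyloxy)cyclohexyl]-6-methylhepta-1,5-dien-4-yl acetate
Product: 20 (4R,6R)-6-[(1S,2R,4R,5S)-4-(tert-butyldimethylsilyloxy)-5-methyl-2-(triethylsilyloxy)cyclohexyl]-2-methylhept-2-en-4-yl acetate
Conditions: H2 (1 atm), RhCl(PPh3)3, benzene, rt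
Reagents that add atoms: none
Why: Homogeneous hydrogenation with RhCl(PPh3)3 (Wilkinson's catalyst) reduces the 1,1-disubstituted alkene and leaves the trisubstituted C10=C11 alkene and the allylic acetate, the usual selectivity of this catalyst. C7 is set by substrate control: in the rotamer with C4–H eclipsing the C7=CH2 bond (least 1,3-allylic strain) one face is screened by the equatorial C5 triethylsilyloxy group, and addition from the open C3 side gives 7R. The catalyst is neutral and both ring oxygens are silylated, so no hydroxyl-directed delivery to the C5 face (which would give 7S) can intervene.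

Step 11
Reactants: 20 (4R,6R)-6-[(1S,2R,4R,5S)-4-(tert-butyldimethylsilyloxy)-5-methyl-2-(triethylsilyloxy)cyclohexyl]-2-methylhept-2-en-4-yl acetate
Product: 21 (4R,6R)-6-[(1S,2R,4R,5S)-4-(tert-butyldimethylsilyloxy)-2-hydroxy-5-methylcyclohexyl]-2-methylhept-2-en-4-yl acetate
Conditions: PPTS, MeOH, CH2Cl2, 0 °C to rt
Reagents that add atoms: none
Why: Acid-catalysed methanolysis removes a triethylsilyl ether much faster than the hindered axial tert-butyldimethylsilyl ether (the usual order of silyl ether lability), and the mild acid should spare the allylic acetate.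

Step 12
Reactants: 21 (4R,6R)-6-[(1S,2R,4R,5S)-4-(tert-butyldimethylsilyloxy)-2-hydroxy-5-methylcyclohexyl]-2-methylhept-2-en-4-yl acetate; 22 angelic acid
Product: 24 (1R,2S,4R,5S)-2-[(2R,4R)-4-acetoxy-6-methylhept-5-en-2-yl]-4-(tert-butyldimethylsilyloxy)-5-methylcyclohexyl (Z)-2-methylbut-2-enoate, via angelic 2,4,6-trichlorobenzoic anhydride 23 (not isolated)
Conditions: 22, 2,4,6-trichlorobenzoyl chloride, Et3N, toluene, rt; then 21, toluene, 80 °C
Reagents that add atoms: none
Why: Yamaguchi-type esterification through mixed anhydride 23: the alcohol attacks the less hindered angeloyl carbonyl. Leaving out DMAP and other nucleophilic catalysts avoids the addition–elimination pathway that turns angelates into tiglates.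

Step 13
Reactants: 24 (1R,2S,4R,5S)-2-[(2R,4R)-4-acetoxy-6-methylhept-5-en-2-yl]-4-(tert-butyldimethylsilyloxy)-5-methylcyclohexyl (Z)-2-methylbut-2-enoate
Product: 25 (1R,2S,4R,5S)-2-[(2R,4R)-4-acetoxy-6-methylhept-5-en-2-yl]-4-hydroxy-5-methylcyclohexyl (Z)-2-methylbut-2-enoate
Conditions: HF·pyridine, pyridine, THF, 0 °C to rt
Reagents that add atoms: none
Why: Fluoride cleavage of the Si–O bond with pyridine-buffered HF·pyridine; the medium is non-basic (no ester cleavage or acyl migration) and only weakly acidic, to spare the allylic acetate.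

## Compound list

1 | 4-methylpent-3-en-1-ol | CC(C)=CCCO | starting material
2 | 4-methylpent-3-enal | CC(C)=CCC=O | intermediate
3 | trans-but-2-ene | C/C=C/C | starting material
4 | (E)-but-2-en-1-ylpotassium ((E)-crotylpotassium) | C/C=C/C[K] | intermediate
5 | (E)-but-2-en-1-ylbis[(1R,2S,3R,5R)-2,6,6-trimethylbicyclo[3.1.1]heptan-3-yl]borane | C/C=C/CB([C@@H]1C[C@@H]2C[C@H]([C@H]1C)C2(C)C)[C@@H]1C[C@@H]2C[C@H]([C@H]1C)C2(C)C | intermediate
6 | (3S,4R)-3,7-dimethylocta-1,6-dien-4-yl bis[(1R,2S,3R,5R)-2,6,6-trimethylbicyclo[3.1.1]heptan-3-yl]borinate | C=C[C@H](C)[C@H](OB([C@@H]1C[C@@H]2C[C@H]([C@H]1C)C2(C)C)[C@@H]1C[C@@H]2C[C@H]([C@H]1C)C2(C)C)CC=C(C)C | intermediate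
7 | (3S,4R)-3,7-dimethylocta-1,6-dien-4-ol | C=C[C@H](C)[C@H](O)CC=C(C)C | intermediate
8 | tert-butyl{[(3S,4R)-3,7-dimethylocta-1,6-dien-4-yl]oxy}dimethylsilane | C=C[C@H](C)[C@H](O[Si](C)(C)C(C)(C)C)CC=C(C)C | intermediate
9 | 9-[(3S,4R)-4-(tert-butyldimethylsilyloxy)-3,7-dimethyloct-6-en-1-yl]-9-borabicyclo[3.3.1]nonane | C1CC2CCCC(C1)B2CC[C@H](C)[C@H](O[Si](C)(C)C(C)(C)C)CC=C(C)C | intermediate
10 | (3S,4R)-4-(tert-butyldimethylsilyloxy)-3,7-dimethyloct-6-en-1-ol | OCC[C@H](C)[C@H](O[Si](C)(C)C(C)(C)C)CC=C(C)C | intermediate
11 | (3S,4R)-4-(tert-butyldimethylsilyloxy)-3,7-dimethyloct-6-enal | O=CC[C@H](C)[C@H](O[Si](C)(C)C(C)(C)C)CC=C(C)C | intermediate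
12 | (1R,2S,4R,5S)-4-(tert-butyldimethylsilyloxy)-5-methyl-2-(prop-1-en-2-yl)cyclohexan-1-ol | O[C@@H]1C[C@H](C)[C@H](O[Si](C)(C)C(C)(C)C)C[C@H]1C(C)=C | intermediate
13 | (1R,2S,4R,5S)-4-(tert-butyldimethylsilyloxy)-5-methyl-2-(prop-1-en-2-yl)-1-(triethylsilyloxy)cyclohexane | CC[Si](CC)(CC)O[C@@H]1C[C@H](C)[C@H](O[Si](C)(C)C(C)(C)C)C[C@H]1C(C)=C | intermediate
14 | 3-methylbut-2-enal | CC(C)=CC=O | starting material
15 | {2-[(1S,2R,4R,5S)-4-(tert-butyldimethylsilyloxy)-5-methyl-2-(triethylsilyloxy)cyclohexyl]prop-2-en-1-yl}potassium | CC[Si](CC)(CC)O[C@@H]1C[C@H](C)[C@H](O[Si](C)(C)C(C)(C)C)C[C@H]1C(=C)C[K] | intermediate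
16 | {2-[(1S,2R,4R,5S)-4-(tert-butyldimethylsilyloxy)-5-methyl-2-(triethylsilyloxy)cyclohexyl]prop-2-en-1-yl}bis[(1S,2R,3S,5S)-2,6,6-trimethylbicyclo[3.1.1]heptan-3-yl]borane | CC[Si](CC)(CC)O[C@@H]1C[C@H](C)[C@H](O[Si](C)(C)C(C)(C)C)C[C@H]1C(=C)CB([C@H]2C[C@H]3C[C@@H]([C@@H]2C)C3(C)C)[C@H]2C[C@H]3C[C@@H]([C@@H]2C)C3(C)C | intermediate
17 | (4R)-2-[(1S,2R,4R,5S)-4-(tert-butyldimethylsilyloxy)-5-methyl-2-(triethylsilyloxy)cyclohexyl]-6-methylhepta-1,5-dien-4-yl bis[(1S,2R,3S,5S)-2,6,6-trimethylbicyclo[3.1.1]heptan-3-yl]borinate | CC[Si](CC)(CC)O[C@@H]1C[C@H](C)[C@H](O[Si](C)(C)C(C)(C)C)C[C@H]1C(=C)C[C@H](C=C(C)C)OB([C@H]2C[C@H]3C[C@@H]([C@@H]2C)C3(C)C)[C@H]2C[C@H]3C[C@@H]([C@@H]2C)C3(C)C | intermediate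
18 | (4R)-2-[(1S,2R,4R,5S)-4-(tert-butyldimethylsilyloxy)-5-methyl-2-(triethylsilyloxy)cyclohexyl]-6-methylhepta-1,5-dien-4-ol | CC[Si](CC)(CC)O[C@@H]1C[C@H](C)[C@H](O[Si](C)(C)C(C)(C)C)C[C@H]1C(=C)C[C@H](C=C(C)C)O | intermediate
19 | (4R)-2-[(1S,2R,4R,5S)-4-(tert-butyldimethylsilyloxy)-5-methyl-2-(triethylsilyloxy)cyclohexyl]-6-methylhepta-1,5-dien-4-yl acetate | CC[Si](CC)(CC)O[C@@H]1C[C@H](C)[C@H](O[Si](C)(C)C(C)(C)C)C[C@H]1C(=C)C[C@H](C=C(C)C)OC(C)=O | intermediate
20 | (4R,6R)-6-[(1S,2R,4R,5S)-4-(tert-butyldimethylsilyloxy)-5-methyl-2-(triethylsilyloxy)cyclohexyl]-2-methylhept-2-en-4-yl acetate | CC[Si](CC)(CC)O[C@@H]1C[C@H](C)[C@H](O[Si](C)(C)C(C)(C)C)C[C@H]1[C@H](C)C[C@H](C=C(C)C)OC(C)=O | intermediate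
21 | (4R,6R)-6-[(1S,2R,4R,5S)-4-(tert-butyldimethylsilyloxy)-2-hydroxy-5-methylcyclohexyl]-2-methylhept-2-en-4-yl acetate | O[C@@H]1C[C@H](C)[C@H](O[Si](C)(C)C(C)(C)C)C[C@H]1[C@H](C)C[C@H](C=C(C)C)OC(C)=O | intermediate
22 | angelic acid ((Z)-2-methylbut-2-enoic acid) | C/C=C(/C)C(=O)O | starting material
23 | (Z)-2-methylbut-2-enoic 2,4,6-trichlorobenzoic anhydride | C/C=C(/C)C(=O)OC(=O)c1c(Cl)cc(Cl)cc1Cl | intermediate
24 | (1R,2S,4R,5S)-2-[(2R,4R)-4-acetoxy-6-methylhept-5-en-2-yl]-4-(tert-butyldimethylsilyloxy)-5-methylcyclohexyl (Z)-2-methylbut-2-enoate | C/C=C(/C)C(=O)O[C@@H]1C[C@H](C)[C@H](O[Si](C)(C)C(C)(C)C)C[C@H]1[C@H](C)C[C@H](C=C(C)C)OC(C)=O | intermediate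
25 | (1R,2S,4R,5S)-2-[(2R,4R)-4-acetoxy-6-methylhept-5-en-2-yl]-4-hydroxy-5-methylcyclohexyl (Z)-2-methylbut-2-enoate | C/C=C(/C)C(=O)O[C@@H]1C[C@H](C)[C@H](O)C[C@H]1[C@H](C)C[C@H](C=C(C)C)OC(C)=O | target

## Step count and least certain steps

Total step count: 13. Longest linear sequence: 13 steps (1 to 25); 3, 14 and 22 enter as purchased components.

**Step 6 (key step).** The most likely failure is poor discrimination between the two chairs: the energy gap between axial silyloxy and axial methyl is under 1 kcal/mol, so ring closure through the methyl-axial chair could erode the diastereoselectivity at C4 and C5. A lesser risk is partial closure with the carbonyl oxygen axial. Fallback (sets out from 2, comes back at 13): close the ring in the all-equatorial series and correct C2 afterwards.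
- Crotylboration of 2 with the (Z)-crotyl reagent from cis-but-2-ene and (+)-Ipc2BOMe would give syn alcohol (3S,4S)-3,7-dimethylocta-1,6-dien-4-ol F1.
- Benzoylation (BzCl, pyridine) gives benzoate F2; 9-BBN followed by NaBO3·4H2O gives primary alcohol F3; Dess–Martin oxidation gives aldehyde F4.
- ZnBr2 then closes the ring through a chair with every substituent equatorial, as in the parent citronellal case, to give cyclohexanol F5.
- TESCl/imidazole gives silyl ether F6, and i-Bu2AlH removes the benzoate to give equatorial alcohol F7.
- Dess–Martin oxidation gives ketone F8, and LiBH(s-Bu)3 at −78 °C attacks from the equatorial side to give axial alcohol F9.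
- TBSOTf/2,6-lutidine converts this into 13.

**Step 10.** The most likely failure is poor facial selectivity, because the screening by the C5 silyloxy group works only while the C4–H-eclipsed rotamer dominates. Rhodium hydride may also move the 1,1-disubstituted alkene to an internal position. Fallback (sets out from 18, comes back at 24): move the alkene into conjugation so that a hydroxyl-directed hydrogenation delivers hydrogen to the correct face.
- Dess–Martin oxidation of 18 gives β,γ-unsaturated ketone F10, and DBU moves the 1,1-disubstituted alkene into conjugation to give (E)-dienone F11.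
- PPTS/MeOH frees the C5 hydroxyl to give hydroxy dienone F12.
- Hydrogenation with [Rh(nbd)(dppb)]BF4 (or Crabtree's catalyst [Ir(cod)(PCy3)(py)]PF6) is now directed by the C5 hydroxyl to the C7=C8 alkene. With C4–H eclipsing that alkene, the carbon in the alkene plane is C8 and not the future methyl group, so delivery from the C5 face gives the 7R ketone F13.
- Angeloylation as in step 12 gives keto ester F14; CBS reduction ((S)-oxazaborolidine, catecholborane) gives the 9R alcohol F15; acetylation gives 24.

**Step 8.** The most likely failures are incomplete or unselective metalation in the presence of two silyl ethers, and weak induction at C9 from an allylborane that carries a bulky chiral 2-substituent. Fallback (sets out from 13, comes back at 18): make the allyl nucleophile by electrophilic substitution and set C9 with a chiral Lewis acid.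
- Ene-type allylic chlorination of 13 (NCS, catalytic PhSeCl) gives allylic chloride F16.
- Bu3SnLi displaces chloride to give allylstannane F17.
- Keck allylation of 14 with the BINOL/Ti(OiPr)4 catalyst of the handedness that favours 9R gives 18.

**Step 2.** The most likely failure is loss of 2 before it is trapped, by evaporation and by acid- or base-promoted migration of its alkene into conjugation. Fallback (sets out from 1, comes back at 7): iridium-catalysed transfer-hydrogenative anti-crotylation of alcohol 1 with but-3-en-2-yl acetate ([Ir(cod)Cl]2, the SEGPHOS antipode that gives the 3S,4R product, 4-cyano-3-nitrobenzoic acid, Cs2CO3, THF, heat) gives 7 directly. The aldehyde then exists only transiently at the metal, and no new isolated compound is needed.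

**Step 12.** The most likely failures are isomerisation of the angeloyl group to the tigloyl group during activation or heating, and slow acylation of the hindered C5 hydroxyl. Fallback (sets out from 21, comes back at 24): build the Z alkene on the molecule.
- Esterification of 21 with 2-[bis(2,2,2-trifluoroethoxy)phosphoryl]propanoic acid (DCC, DMAP) gives phosphonate ester F18.
- Still–Gennari olefination with acetaldehyde (KN(SiMe3)2, 18-crown-6, THF, −78 °C) gives the Z-trisubstituted enoate 24.

Further compounds
F1 | step 6 | (3S,4S)-3,7-dimethylocta-1,6-dien-4-ol | C=C[C@H](C)[C@@H](O)CC=C(C)C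
F2 | step 6 | (3S,4S)-3,7-dimethylocta-1,6-dien-4-yl benzoate | C=C[C@H](C)[C@@H](OC(=O)c1ccccc1)CC=C(C)C
F3 | step 6 | (3S,4S)-1-hydroxy-3,7-dimethyloct-6-en-4-yl benzoate | OCC[C@H](C)[C@@H](OC(=O)c1ccccc1)CC=C(C)C
F4 | step 6 | (3S,4S)-3,7-dimethyl-1-oxooct-6-en-4-yl benzoate | O=CC[C@H](C)[C@@H](OC(=O)c1ccccc1)CC=C(C)C
F5 | step 6 | (1S,2S,4R,5S)-4-hydroxy-2-methyl-5-(prop-1-en-2-yl)cyclohexyl benzoate | O[C@@H]1C[C@H](C)[C@@H](OC(=O)c2ccccc2)C[C@H]1C(C)=C
F6 | step 6 | (1S,2S,4R,5S)-2-methyl-5-(prop-1-en-2-yl)-4-(triethylsilyloxy)cyclohexyl benzoate | CC[Si](CC)(CC)O[C@@H]1C[C@H](C)[C@@H](OC(=O)c2ccccc2)C[C@H]1C(C)=C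
F7 | step 6 | (1S,2S,4R,5S)-2-methyl-5-(prop-1-en-2-yl)-4-(triethylsilyloxy)cyclohexan-1-ol | CC[Si](CC)(CC)O[C@@H]1C[C@H](C)[C@@H](O)C[C@H]1C(C)=C
F8 | step 6 | (2S,4R,5S)-2-methyl-5-(prop-1-en-2-yl)-4-(triethylsilyloxy)cyclohexan-1-one | CC[Si](CC)(CC)O[C@@H]1C[C@H](C)C(=O)C[C@H]1C(C)=C
F9 | step 6 | (1R,2S,4R,5S)-2-methyl-5-(prop-1-en-2-yl)-4-(triethylsilyloxy)cyclohexan-1-ol | CC[Si](CC)(CC)O[C@@H]1C[C@H](C)[C@H](O)C[C@H]1C(C)=C
F10 | step 10 | 2-[(1S,2R,4R,5S)-4-(tert-butyldimethylsilyloxy)-5-methyl-2-(triethylsilyloxy)cyclohexyl]-6-methylhepta-1,5-dien-4-one | CC[Si](CC)(CC)O[C@@H]1C[C@H](C)[C@H](O[Si](C)(C)C(C)(C)C)C[C@H]1C(=C)CC(=O)C=C(C)C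
F11 | step 10 | (E)-6-[(1S,2R,4R,5S)-4-(tert-butyldimethylsilyloxy)-5-methyl-2-(triethylsilyloxy)cyclohexyl]-2-methylhepta-2,5-dien-4-one | CC[Si](CC)(CC)O[C@@H]1C[C@H](C)[C@H](O[Si](C)(C)C(C)(C)C)C[C@H]1/C(C)=C/C(=O)C=C(C)C
F12 | step 10 | (E)-6-[(1S,2R,4R,5S)-4-(tert-butyldimethylsilyloxy)-2-hydroxy-5-methylcyclohexyl]-2-methylhepta-2,5-dien-4-one | O[C@@H]1C[C@H](C)[C@H](O[Si](C)(C)C(C)(C)C)C[C@H]1/C(C)=C/C(=O)C=C(C)C
F13 | step 10 | (6R)-6-[(1S,2R,4R,5S)-4-(tert-butyldimethylsilyloxy)-2-hydroxy-5-methylcyclohexyl]-2-methylhept-2-en-4-one | O[C@@H]1C[C@H](C)[C@H](O[Si](C)(C)C(C)(C)C)C[C@H]1[C@H](C)CC(=O)C=C(C)C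
F14 | step 10 | (1R,2S,4R,5S)-4-(tert-butyldimethylsilyloxy)-5-methyl-2-[(2R)-6-methyl-4-oxohept-5-en-2-yl]cyclohexyl (Z)-2-methylbut-2-enoate | C/C=C(/C)C(=O)O[C@@H]1C[C@H](C)[C@H](O[Si](C)(C)C(C)(C)C)C[C@H]1[C@H](C)CC(=O)C=C(C)C
F15 | step 10 | (1R,2S,4R,5S)-4-(tert-butyldimethylsilyloxy)-2-[(2R,4R)-4-hydroxy-6-methylhept-5-en-2-yl]-5-methylcyclohexyl (Z)-2-methylbut-2-enoate | C/C=C(/C)C(=O)O[C@@H]1C[C@H](C)[C@H](O[Si](C)(C)C(C)(C)C)C[C@H]1[C@H](C)C[C@H](C=C(C)C)O
F16 | step 8 | (1R,2S,4R,5S)-4-(tert-butyldimethylsilyloxy)-2-(3-chloroprop-1-en-2-yl)-5-methyl-1-(triethylsilyloxy)cyclohexane | CC[Si](CC)(CC)O[C@@H]1C[C@H](C)[C@H](O[Si](C)(C)C(C)(C)C)C[C@H]1C(=C)CCl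
F17 | step 8 | tributyl{2-[(1S,2R,4R,5S)-4-(tert-butyldimethylsilyloxy)-5-methyl-2-(triethylsilyloxy)cyclohexyl]prop-2-en-1-yl}stannane | CC[Si](CC)(CC)O[C@@H]1C[C@H](C)[C@H](O[Si](C)(C)C(C)(C)C)C[C@H]1C(=C)C[Sn](CCCC)(CCCC)CCCC
F0 | step 2 | none | none
F18 | step 12 | (1R,2S,4R,5S)-2-[(2R,4R)-4-acetoxy-6-methylhept-5-en-2-yl]-4-(tert-butyldimethylsilyloxy)-5-methylcyclohexyl 2-[bis(2,2,2-trifluoroethoxy)phosphoryl]propanoate | CC(C(=O)O[C@@H]1C[C@H](C)[C@H](O[Si](C)(C)C(C)(C)C)C[C@H]1[C@H](C)C[C@H](C=C(C)C)OC(C)=O)P(=O)(OCC(F)(F)F)OCC(F)(F)F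
A1 | alternative 1 | (4R,6R)-2-methyl-6-[(1S)-4-methylcyclohexa-2,4-dien-1-yl]hept-2-en-4-yl acetate | C1=CC(C)=CC[C@H]1[C@H](C)C[C@H](C=C(C)C)OC(C)=O
A2 | alternative 1 | singlet oxygen (dioxygen) | O=O
A3 | alternative 1 | (4R,6R)-2-methyl-6-[5-methyl-2,3-dioxabicyclo[2.2.2]oct-5-en-7-yl]hept-2-en-4-yl acetate, peroxide bridge anti to the side chain | O2[C@@H]1C=C(C)[C@H](O2)C[C@H]1[C@H](C)C[C@H](C=C(C)C)OC(C)=O
A4 | alternative 2 | (1R,2S,4R,5S)-1,4-bis(tert-butyldimethylsilyloxy)-2-ethenyl-5-methylcyclohexane | CC(C)(C)[Si](C)(C)O[C@@H]1C[C@H](C)[C@H](O[Si](C)(C)C(C)(C)C)C[C@H]1C=C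
A5 | alternative 2 | trimethylaluminium | C[Al](C)C
A6 | alternative 2 | 3-methylbut-2-enoyl chloride | CC(C)=CC(=O)Cl
A7 | alternative 2 | (6R)-6-[(1S,2R,4R,5S)-2,4-bis(tert-butyldimethylsilyloxy)-5-methylcyclohexyl]-2-methylhept-2-en-4-one | CC(C)(C)[Si](C)(C)O[C@@H]1C[C@H](C)[C@H](O[Si](C)(C)C(C)(C)C)C[C@H]1[C@H](C)CC(=O)C=C(C)C
A8 | alternative 3 | (4R,6R)-6-(tert-butyldimethylsilyloxy)-4,8-dimethyl-3-methylidenenon-7-en-2-one | CC(=O)C(=C)[C@H](C)C[C@H](C=C(C)C)O[Si](C)(C)C(C)(C)C
A9 | alternative 3 | hydroxyacetone | CC(=O)CO
A10 | alternative 3 | (4R,6S)-6-[(2R,4R)-4-(tert-butyldimethylsilyloxy)-6-methylhept-5-en-2-yl]-4-hydroxy-3-methylcyclohex-2-en-1-one | O=C1C=C(C)[C@H](O)C[C@H]1[C@H](C)C[C@H](C=C(C)C)O[Si](C)(C)C(C)(C)C
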